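## Retrosynthetic overview

1. Target 13 (C2 = R) comes from flavan 12 by removal of two MOM ethers. Rings A and B are bought aromatic, a temporary oxetane ring is made first, and ring C (the dihydropyran) is formed last.
2. Ring C is cut at C4–C4a and O1–C8a. This gives aryl iodide 6 (iodine on the future C8a) and (R)-2-(3,5-dimethoxyphenyl)oxetane 11, joined in one Pd/norbornene (Catellani-type) annulation that opens the strained oxetane.
3. Enabling feature: ring A is a 6-prenylphloroglucinol with a local mirror axis through C6 and C8a (C5–O and C7–O flank C6), so an iodide at C8a has two equivalent ortho C–H bonds (future C4a and C8). The only stereocenter, C2, sits at a benzylic C–O bond that is never broken, so the O1–C2–C3–C4 unit can be stored in an oxetane that delivers the C4 electrophile and the O1 nucleophile from one ring.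
4. 6 comes from resorcinol by directed ortho-metalation/prenylation, sterically controlled Ir C–H borylation and Cu iododeboronation. 11 comes from β-keto ester 7 by asymmetric transfer hydrogenation (sets C2), ester reduction and Williamson closure.

Key step: step 9

Remark: C2 of the target is R by the sequence rule (O1 > aryl > C3 > H); this center is set in step 5 and no bond to it is broken afterwards.

## Route

Step 1
Reactants: 1 resorcinol
Product: 2 1,3-bis(methoxymethoxy)benzene
Conditions: NaH (2.4 equiv), MOMCl (2.3 equiv), DMF, 0 °C → rt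
Reagents that add atoms: chloromethyl methyl ether (MOMCl), COCCl
Why: Williamson O-alkylation of both phenoxides; the MOM ethers serve as base-stable protecting groups and as directing groups for step 2.

Step 2
Reactants: 2 1,3-bis(methoxymethoxy)benzene
Product: 4 1,3-bis(methoxymethoxy)-2-(3-methylbut-2-en-1-yl)benzene, via aryllithium 3 (not isolated)
Conditions: n-BuLi (1.1 equiv), TMEDA, THF, 0 °C; then CuI (10 mol %), prenyl bromide (1.3 equiv), −78 °C → rt
Reagents that add atoms: prenyl bromide (1-bromo-3-methylbut-2-ene), CC(C)=CCBr
Why: Directed ortho-metalation, in which the two MOM ethers cooperatively direct lithiation to the carbon between them, followed by copper-catalysed SN2 allylation that should give the linear prenyl arene.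

Step 3
Reactants: 4 1,3-bis(methoxymethoxy)-2-(3-methylbut-2-en-1-yl)benzene
Product: 5 2-[3,5-bis(methoxymethoxy)-4-(3-methylbut-2-en-1-yl)phenyl]-4,4,5,5-tetramethyl-1,3,2-dioxaborolane
Conditions: [Ir(OMe)(cod)]2 (1.5 mol %), 4,4'-di-tert-butyl-2,2'-bipyridine (3 mol %), B2pin2 (1.0 equiv), THF, 65 °C
Reagents that add atoms: bis(pinacolato)diboron, CC1(C)OB(OC1(C)C)B1OC(C)(C)C(C)(C)O1
Why: Sterically governed iridium-catalysed aromatic C–H borylation; the only ring C–H without an ortho substituent is the one para to the prenyl group, and the trisubstituted alkene should be too hindered to be hydroborated.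

Step 4
Reactants: 5 the aryl boronate of step 3
Product: 6 5-iodo-1,3-bis(methoxymethoxy)-2-(3-methylbut-2-en-1-yl)benzene
Conditions: CuI (10 mol %), 1,10-phenanthroline (20 mol %), KI (1.5 equiv), MeOH/H2O, air, 80 °C
Reagents that add atoms: potassium iodide, [K+].[I-]
Why: Copper-mediated oxidative iododeboronation replaces C–B by C–I at the same carbon without electrophilic iodine, so the alkene and the electron-rich ring should be untouched.

Step 5
Reactants: 7 ethyl 3-(3,5-dimethoxyphenyl)-3-oxopropanoate
Product: 8 ethyl (3R)-3-(3,5-dimethoxyphenyl)-3-hydroxypropanoate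
Conditions: RuCl[(R,R)-TsDPEN](p-cymene) (1 mol %), HCO2H/Et3N (5:2), DMF, 40 °C
Reagents that add atoms: none
Why: Noyori asymmetric transfer hydrogenation of an aryl ketone; the (R,R) ligand should deliver hydride to the face that gives the (R)-carbinol (aryl ranked above CH2CO2Et), which becomes C2 of the target.

Step 6
Reactants: 8 ethyl (3R)-3-(3,5-dimethoxyphenyl)-3-hydroxypropanoate
Product: 9 (1R)-1-(3,5-dimethoxyphenyl)propane-1,3-diol
Conditions: LiBH4 (2 equiv), THF, 0 °C → rt; aqueous work-up
Reagents that add atoms: none
Why: Hydride reduction of the ester, assisted by the β-alkoxide; the stereocenter is not involved.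

Step 7
Reactants: 9 (1R)-1-(3,5-dimethoxyphenyl)propane-1,3-diol
Product: 10 (3R)-3-(3,5-dimethoxyphenyl)-3-hydroxypropyl 4-methylbenzenesulfonate
Conditions: TsCl (1.05 equiv), Et3N (1.5 equiv), DMAP (5 mol %), CH2Cl2, −10 → 0 °C
Reagents that add atoms: 4-toluenesulfonyl chloride (TsCl), Cc1ccc(cc1)S(Cl)(=O)=O
Why: Selective sulfonylation of the primary over the secondary benzylic hydroxyl on steric grounds; the benzylic C–O bond is left alone.

Step 8
Reactants: 10 (3R)-3-(3,5-dimethoxyphenyl)-3-hydroxypropyl 4-methylbenzenesulfonate
Product: 11 (2R)-2-(3,5-dimethoxyphenyl)oxetane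
Conditions: KOtBu (1.2 equiv), THF, 0 °C → rt
Reagents that add atoms: none
Why: Intramolecular Williamson etherification (4-exo-tet): the benzylic alkoxide displaces the primary tosylate, so the C–O bond at the stereocenter is never broken and R is retained.

Step 9
Reactants: 6 5-iodo-1,3-bis(methoxymethoxy)-2-(3-methylbut-2-en-1-yl)benzene; 11 (2R)-2-(3,5-dimethoxyphenyl)oxetane
Product: 12 (2R)-2-(3,5-dimethoxyphenyl)-5,7-bis(methoxymethoxy)-6-(3-methylbut-2-en-1-yl)chromane
Conditions: Pd(OAc)2 (10 mol %), RuPhos (20 mol %), isopropyl bicyclo[2.2.1]hept-5-ene-2-carboxylate (50 mol %), Cs2CO3 (1.5 equiv), 11 (1.5 equiv), 1,4-dioxane, 110 °C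
Reagents that add atoms: none
Why: Proposed new method: zerovalent palladium adds oxidatively to the C–I bond of 6, norbornene insertion and carbonate-assisted palladation of one of the two equivalent ortho C–H bonds give the aryl–norbornyl palladacycle of divalent palladium, which opens oxetane 11 by SN2-type oxidative addition at its unsubstituted CH2 (release of about 106 kJ/mol of ring strain) to a tetravalent alkyl(alkoxo)palladium species; C(sp2)–C(sp3) reductive elimination then forms C4–C4a, β-carbon elimination expels norbornene, and C(sp2)–O reductive elimination forms O1–C8a. The closest known reaction types are the Pd/norbornene (Catellani) annulation of aryl iodides with epoxides to 2,3-dihydrobenzofurans and the ortho-alkylation/ipso-amination of aryl iodides with bromoalkylamines to indolines and tetrahydroquinolines; this is the four-membered-ring homologue of the former. Ring C is the only ring closed; it closes last, by reductive elimination from a seven-membered aryl(alkoxo)palladium chelate, so the oxetane is formally inserted into the C8a–I/C4a–H edge of ring A in a (3+3) annulation. No stereocenter is created: C2 keeps the R configuration of 11 because only the O–CH2 bond of the oxetane is cleaved and no bond to the benzylic carbon is touched. The step needs site selectivity on ring A, which the mirror symmetry of 6 makes automatic; attack at CH2 rather than the benzylic carbon, which the SN2 character of the opening and the non-cation-stabilising meta-dimethoxyaryl group should secure; and a single annulation, which is favoured because the alkoxide appears only after the C–C bond is made (no open-chain aryl ether can form first) and because the remaining ortho C–H is shielded by its neighbouring OMOM group.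

Step 10
Reactants: 12 (2R)-2-(3,5-dimethoxyphenyl)-5,7-bis(methoxymethoxy)-6-(3-methylbut-2-en-1-yl)chromane
Product: 13 (2R)-2-(3,5-dimethoxyphenyl)-6-(3-methylbut-2-en-1-yl)chromane-5,7-diol (target)
Conditions: 3 M aq. HCl/MeOH (1:10), 45 °C
Reagents that add atoms: none
Why: Acid-catalysed acetal methanolysis of the two aryl MOM ethers; the aryl methyl ethers, the trisubstituted alkene and the C2 benzylic ether (no cation stabilisation from the meta-dimethoxyaryl group) should survive mild acid, so C2 stays R.

## Compound list

1 | resorcinol (benzene-1,3-diol) | Oc1cccc(O)c1 | starting material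
2 | 1,3-bis(methoxymethoxy)benzene | COCOc1cccc(OCOC)c1 | intermediate
3 | [2,6-bis(methoxymethoxy)phenyl]lithium (not isolated) | [Li]c1c(OCOC)cccc1OCOC | intermediate
4 | 1,3-bis(methoxymethoxy)-2-(3-methylbut-2-en-1-yl)benzene | COCOc1cccc(OCOC)c1CC=C(C)C | intermediate
5 | 2-[3,5-bis(methoxymethoxy)-4-(3-methylbut-2-en-1-yl)phenyl]-4,4,5,5-tetramethyl-1,3,2-dioxaborolane | COCOc1cc(cc(OCOC)c1CC=C(C)C)B1OC(C)(C)C(C)(C)O1 | intermediate
6 | 5-iodo-1,3-bis(methoxymethoxy)-2-(3-methylbut-2-en-1-yl)benzene | COCOc1cc(I)cc(OCOC)c1CC=C(C)C | intermediate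
7 | ethyl 3-(3,5-dimethoxyphenyl)-3-oxopropanoate | CCOC(=O)CC(=O)c1cc(OC)cc(OC)c1 | starting material
8 | ethyl (3R)-3-(3,5-dimethoxyphenyl)-3-hydroxypropanoate | CCOC(=O)C[C@@H](O)c1cc(OC)cc(OC)c1 | intermediate
9 | (1R)-1-(3,5-dimethoxyphenyl)propane-1,3-diol | OCC[C@@H](O)c1cc(OC)cc(OC)c1 | intermediate
10 | (3R)-3-(3,5-dimethoxyphenyl)-3-hydroxypropyl 4-methylbenzenesulfonate | Cc1ccc(cc1)S(=O)(=O)OCC[C@@H](O)c1cc(OC)cc(OC)c1 | intermediate
11 | (2R)-2-(3,5-dimethoxyphenyl)oxetane | COc1cc(OC)cc([C@H]2CCO2)c1 | intermediate
12 | (2R)-2-(3,5-dimethoxyphenyl)-5,7-bis(methoxymethoxy)-6-(3-methylbut-2-en-1-yl)chromane | COc1cc(OC)cc([C@H]2CCc3c(cc(OCOC)c(CC=C(C)C)c3OCOC)O2)c1 | intermediate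
13 | (2R)-2-(3,5-dimethoxyphenyl)-6-(3-methylbut-2-en-1-yl)chromane-5,7-diol | COc1cc(OC)cc([C@H]2CCc3c(cc(O)c(CC=C(C)C)c3O)O2)c1 | target

## Step count and risks

Total steps: 10. Longest linear sequence: 6 (steps 1–4, 9, 10; the oxetane branch, steps 5–8, 9, 10, is equally long).

Steps most likely to fail:

1. Step 9 (Proposed new method). Possible failures:
   - C–H palladation next to the OMOM group may be slow, so the aryl–norbornyl palladium intermediate could collapse to a norbornene-containing benzocyclobutene or be reduced at the iodide carbon.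
   - Oxetane opening may be too slow to compete with these paths.
   - A second ortho alkylation may occur before norbornene is expelled.
   - The palladium alkoxide may undergo β-hydride elimination to the ketone.

   Fallback, known chemistry only, setting out from boronate 5 and returning at 12: oxidation of 5 with H2O2/NaOH in THF–water should give 3,5-bis(methoxymethoxy)-4-(3-methylbut-2-en-1-yl)phenol F1. Magnesium-mediated ortho-formylation (MgCl2, Et3N, paraformaldehyde, MeCN, reflux) at either of the two equivalent ortho positions should give 2-hydroxy-4,6-bis(methoxymethoxy)-5-(3-methylbut-2-en-1-yl)benzaldehyde F2. Claisen–Schmidt condensation with 3',5'-dimethoxyacetophenone (KOH, EtOH) should give (E)-1-(3,5-dimethoxyphenyl)-3-[2-hydroxy-4,6-bis(methoxymethoxy)-5-(3-methylbut-2-en-1-yl)phenyl]prop-2-en-1-one F3. One-pot transfer hydrogenation of C=C and then C=O with RuCl[(S,S)-TsDPEN](p-cymene) and HCO2H/Et3N should give 2-[(3S)-3-(3,5-dimethoxyphenyl)-3-hydroxypropyl]-3,5-bis(methoxymethoxy)-4-(3-methylbut-2-en-1-yl)phenol F4. Mitsunobu cyclisation (PPh3, DIAD, THF, 0 °C) closes O1–C2 with inversion and should deliver (R)-12. Here the stereocenter is set by the catalyst and inverted once, instead of being carried through.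

2. Step 3. Iridium hydride or pinacolborane may hydroborate or isomerise the prenyl alkene, or borylate its allylic/vinylic C–H bonds, in competition with arene borylation.

   Fallback, setting out from 2 (through aryllithium 3) and returning at 5: the alkene is introduced only after the C–H borylation. Trapping 3 with 1,2-dibromoethane should give 2-bromo-1,3-bis(methoxymethoxy)benzene F5. Iridium-catalysed borylation of this alkene-free arene (same catalyst as step 3) should give 2-[4-bromo-3,5-bis(methoxymethoxy)phenyl]-4,4,5,5-tetramethyl-1,3,2-dioxaborolane F6. A base-free, linear-selective Negishi coupling of the aryl bromide with prenylzinc bromide (Me2C=CHCH2ZnBr; Pd(OAc)2, CPhos, THF) should leave the boronate untouched and give 5.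

3. Step 10. Protic acid may add the freed C5 or C7 hydroxyl across the neighbouring prenyl alkene (cyclisation to a dimethylchromane ring), or add HCl/MeOH to the alkene, before both acetals are cleaved.

   Fallback, setting out from 12 and returning at 13: the acetals are exchanged for silyl ethers under non-protic, buffered conditions instead of being solvolysed. TMSOTf with 2,2'-bipyridyl in MeCN at 0 °C should convert both aryl MOM ethers into (2R)-2-(3,5-dimethoxyphenyl)-6-(3-methylbut-2-en-1-yl)-5,7-bis(trimethylsilyloxy)chromane F7, and addition of water at rt should hydrolyse the two aryl silyl ethers to 13.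

## Further compounds

F1 | step 9 | 3,5-bis(methoxymethoxy)-4-(3-methylbut-2-en-1-yl)phenol | COCOc1cc(O)cc(OCOC)c1CC=C(C)C
F2 | step 9 | 2-hydroxy-4,6-bis(methoxymethoxy)-5-(3-methylbut-2-en-1-yl)benzaldehyde | O=Cc1c(O)cc(OCOC)c(CC=C(C)C)c1OCOC
F3 | step 9 | (E)-1-(3,5-dimethoxyphenyl)-3-[2-hydroxy-4,6-bis(methoxymethoxy)-5-(3-methylbut-2-en-1-yl)phenyl]prop-2-en-1-one | COc1cc(OC)cc(c1)C(=O)/C=C/c1c(O)cc(OCOC)c(CC=C(C)C)c1OCOC
F4 | step 9 | 2-[(3S)-3-(3,5-dimethoxyphenyl)-3-hydroxypropyl]-3,5-bis(methoxymethoxy)-4-(3-methylbut-2-en-1-yl)phenol | COc1cc(OC)cc([C@@H](O)CCc2c(O)cc(OCOC)c(CC=C(C)C)c2OCOC)c1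
F5 | step 3 | 2-bromo-1,3-bis(methoxymethoxy)benzene | COCOc1cccc(OCOC)c1Br
F6 | step 3 | 2-[4-bromo-3,5-bis(methoxymethoxy)phenyl]-4,4,5,5-tetramethyl-1,3,2-dioxaborolane | COCOc1cc(cc(OCOC)c1Br)B1OC(C)(C)C(C)(C)O1
F7 | step 10 | (2R)-2-(3,5-dimethoxyphenyl)-6-(3-methylbut-2-en-1-yl)-5,7-bis(trimethylsilyloxy)chromane | COc1cc(OC)cc([C@H]2CCc3c(cc(O[Si](C)(C)C)c(CC=C(C)C)c3O[Si](C)(C)C)O2)c1
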